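## Structural features

The target is a daucane ester: a cyclopentane (ring A, C1–C5) trans-fused to a cycloheptane (ring B, C1 and C5–C10). Daucane numbering is used throughout: C1 is the methyl-bearing quaternary fusion carbon, C4 the isopropyl carbinol, C5 the fusion CH, C14 the oxirane CH2, and β denotes the face of the C1 methyl group. There are seven stereocentres in two contiguous runs, C4–C5–C6 and C8–C9–C10–C1: 1β-methyl, 4β-OH, 5α-H, 6α-O-isovaleryl, 8α-oxirane oxygen, 9α-OH and 10α-OH, i.e. (1S,4R,5S,6S,8S,9S,10S). Every oxygen on ring B is on the α face; the angular methyl and the C4 hydroxyl are on the β face. The fragile groups are the spiro-oxirane, which sits within reach of the C9 and C4 hydroxyls and opens under acid, and the secondary ester, which would be expelled by β-elimination if it stood beside a C8 ketone. While C6 is a ketone, the tertiary β-hydroxy unit at C4 is also open to retro-aldol cleavage and dehydration. The real difficulty is the quaternary C1 in absolute sense together with the trans ring fusion and the fully substituted C4, followed by α-face oxygenation of C8–C10 on a hindered ring. The feature exploited is that C4(OH)(iPr)–C5(H)–C6(O) is an aldol unit once C6 is a carbonyl, and the C1 methyl is β to that carbonyl. A C5=C1 enone in ring B can therefore accept methyl at C1 and use the resulting C5 enolate to close ring A onto a side-chain isopropyl ketone. C8 is 1,3 to C6, so ring B maps onto cycloheptane-1,3-dione with one carbonyl masked.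

## Logic of the disconnections

26 to 25: the two C–O bonds of the oxirane (C8–O and C14–O) are cut. The oxygen lies syn to the C9 hydroxyl, which is the outcome expected of a hydroxyl-directed oxygen transfer to an exocyclic alkene. This removes the most sensitive group and one stereocentre. The forward step needs a free allylic C9–OH, a single alkene and conditions that spare the ester.

25 to 22 (through 24 and 23): the acyl C–O bond at O6 is cut and the C9/C10 diol and O6 are given temporary groups. The ester is introduced only after all carbonyl chemistry at C8, so that a β-acyloxy ketone never exists. The gain is a robust silyl ether at O6 and an acetonide at O9/O10 during the C8 chemistry. The demand is orthogonal removal: fluoride for silicon, aqueous acid for the acetonide, acylation only at O6.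

22 to 21: the C8=C14 bond is cut, returning C8 to a ketone and C14 to a one-carbon reagent. The forward methylenation must be non-basic, because C9 is an epimerisable α-alkoxy centre and C6 and C10 carry β-oxygen leaving groups.

21 to 19 (through 20): the C9–O and C10–O bonds are cut as a syn addition to a C9=C10 enone. This removes two stereocentres at once. The forward step needs α-face attack, which the axial C1 methyl over the β face of C10 should provide, and an oxidant able to turn over an electron-poor alkene.

19 to 14 (through 16 and 15): the C9=C10 unsaturation is removed (C9–H and C10–H restored) and the C8 carbonyl is returned to its dioxolane. The C8 ketone is what activates C9. The forward step must enolise toward C9 and not C7, which is why O6 carries a bulky, non-leaving silyl group at this stage.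

14 to 13: the C6–H bond is cut, returning C6 to the ketone of the aldol unit. The forward reduction must deliver hydride to the β face of C6, which is the more hindered one, so it has to be carried there by the C4 hydroxyl.

13 to 11: the C1–CH3 and C4–C5 bonds are cut together. This opens ring A, removes three stereocentres and leaves an achiral monocyclic enone-dione. The forward step needs a chiral catalyst to choose the enone face at C1, an enolate formed only at C5, and an aldol closure giving the 4β-hydroxy, 5α-H (trans-fused) arrangement.

11 to 9 (through 10): the C4 carbonyl is traced to a trisubstituted alkene via its epoxide, C4 gaining its oxygen and C11 its hydrogen by a 1,2-hydride shift. The alkene is an inert placeholder that survives organomagnesium and palladium chemistry. The forward rearrangement must favour hydride over alkyl shift and spare the ketal.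

9 to 5 and 6: the C1–C2 bond is cut, giving a simple enone and a homoprenyl nucleophile. The forward sequence is conjugate addition with enolate trapping and re-dehydrogenation, which can only restore the C5=C1 double bond.

5 to 1 and 2 (through 3): the C5=C1 unsaturation and the two ketal C–O bonds are removed, arriving at the symmetrical dione. The forward steps need mono-protection of a 1,3-dione and kinetic enolisation away from C7.

## Other disconnections considered

Alternative 1: The cut goes through both ring alkenes of a bicyclic diene, C5=C6 in ring B and C3=C4 in ring A. In the forward sense the second-generation Grubbs catalyst would convert the open-chain dienyne A2 into the diene A1 by ring-closing enyne metathesis followed by ring-closing metathesis.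
- In favour: A2 already holds C1, C9 and C10 with their oxygens, so the α-diol is built on a flexible chain and not on a hindered ring. Metathesis creates no stereocentre, so the ring-forming step carries no ring-fusion gamble. On both counts this alternative is the better plan.
- Against: A2 needs a quaternary stereocentre flanked by a protected diol on an acyclic chain. The isopropyl-substituted alkyne beside that centre is a slow metathesis partner.
- Against: A1 must still be converted from a C3=C4–C5=C6 diene into the C4 carbinol, the 5α hydrogen and the C6 oxygen. That is a net 1,3-dioxygenation with two controlled hydrogen deliveries, for which the diene offers no handle. The C8 silyl ether of A1 would be oxidised later, so its configuration is immaterial.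
- Comparison: structurally it solves C8–C10 earlier but postpones the C4–C5–C6 triad, which the chosen key step builds directly. Mechanistically it is more predictable in the ring closure and less so afterwards. In step count, the preparation of A2 is expected to be longer than the five steps to the chosen precursor, and the redox work after A1 no shorter than the chosen end-game.

Alternative 2: The cut removes C6 and C7 from ring B (bonds C5–C6 and C7–C8), leaving the cis-diquinane 1,3-dione A4. Forward, irradiation of the enol of A4 with propa-1,2-diene A5 would give a methylenecyclobutane across C5=C8. Retro-aldol cleavage of the temporary C5–C8 bond would expand the ring to the methylene dione A3 (De Mayo reaction).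
- In favour: C4, C6 and C8 appear together at the carbonyl or masked-carbonyl level without any ketal chemistry. The quaternary C1 sits in a small rigid bicycle that is easy to secure enantiopure. In steps to the bicyclic core it is the better plan.
- Against: the orientation of allene addition is not assured. A3 has a β,γ-unsaturated ketone (C6 methylene, C5–H, C4 carbonyl) that can slip into conjugation.
- Against: the isopropyl group must be added intermolecularly to C4, from the α face, on an enolisable ketone, in the presence of the C8 ketone. C5 is set only by protonation.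
- Comparison: it is equal to the chosen plan on the late C8–C10 problem and on the ring-fusion uncertainty, which is thermodynamic in both. It is weaker on the C4 carbinol, where the chosen plan uses an intramolecular, metal-organised aldol. The photochemical step is a scale limitation the chosen plan does not have.

Alternative 3: The cut goes through C7–C8 and C1–C10, dividing the skeleton into the vinylcyclopentene A7 (fragment 1) and the siloxyvinyl diazoacetate A8 (fragment 2). Forward, Rh2(DOSP)4 would generate the vinylcarbenoid from A8 and cyclopropanate the vinyl group of A7. The cis-divinylcyclopropane would then undergo Cope rearrangement to the cycloheptadiene A6.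
- In favour: the route is convergent. C1 and C10 are formed together under catalyst control through a concerted boat-type rearrangement, and C14 is already present as the ester carbon. A later hydroboration of C5=C6 from the α face would deliver 5α-H and 6α-OH together. On convergence, on the C1/C10 relationship and on the ring fusion this is the better plan.
- Against: the Cope step must bond to a fully substituted alkene terminus (C1), the less established case. After A6 the isopropyl group has to be added to the C4 ketone with facial control. The C8 enoate must be reworked into the spiro-oxirane with a C9 hydroxyl (reduction, oxygen transposition to C9, new exocyclic alkene).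
- Comparison: it is shorter to the bicycle, but probably no shorter overall. The chosen plan is better on the C4 carbinol and needs no diazo compound.

Key step: step 6

Remark: the sense of induction of the phosphoramidite ligand L* (a 2,2'-biphenol-derived phosphoramidite of a C2-symmetric bis(1-phenylethyl)amine) in step 6 is assumed to follow that of simple 3-alkylcycloalkenones; L* means whichever ligand antipode gives the 1R enolate 12.

## Route

Step 1
Reactants: 1 cycloheptane-1,3-dione; 2 1,2-bis(trimethylsilyloxy)ethane
Product: 3 1,4-dioxaspiro[4.6]undecan-7-one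
Conditions: Me3SiOTf (2 mol%), CH2Cl2, −78 → −20 °C; pyridine quench
Reagents that add atoms: none
Why: Under aprotic silyl triflate catalysis at low temperature (Noyori-type ketalisation) the largely non-enolised dione reacts as a simple ketone; one equivalent of 2 should stop at the mono-ketal because the remaining carbonyl is hindered and inductively deactivated, and the absence of protic acid and heat avoids opening of the β-keto ketal to a hydroxyethyl vinylogous ester.

Step 2
Reactants: 3 1,4-dioxaspiro[4.6]undecan-7-one
Product: 5 1,4-dioxaspiro[4.6]undec-8-en-7-one, via trimethylsilyl enol ether 4 (not isolated)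
Conditions: LiN(iPr)2, Me3SiCl, THF, −78 °C; then Pd(OAc)2 (1.05 equiv), MeCN, rt
Reagents that add atoms: none
Why: Kinetic deprotonation should occur at C5 because the C7 methylene is neopentylic, flanked by the ketal carbon; Saegusa–Ito oxidation of the trapped enol ether (divalent palladium enolate, β-hydride elimination from C1, release of zerovalent palladium) gives the enone.

Step 3
Reactants: 5 1,4-dioxaspiro[4.6]undec-8-en-7-one; 6 5-bromo-2-methylpent-2-ene
Product: 9 9-(4-methylpent-3-en-1-yl)-1,4-dioxaspiro[4.6]undec-8-en-7-one, via (4-methylpent-3-en-1-yl)magnesium bromide 7 (not isolated), via trimethylsilyl enol ether 8 (not isolated)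
Conditions: 6, Mg, THF, rt; then 5, CuBr·SMe2 (10 mol%), Me3SiCl, THF, −78 °C; then Pd(OAc)2 (1.05 equiv), MeCN, rt
Reagents that add atoms: none
Why: Copper-catalysed, Me3SiCl-accelerated conjugate addition of the Grignard reagent places the chain on C1 and leaves a C5=C6 silyl enol ether, so the following Saegusa–Ito oxidation can only remove the hydrogen at C1 and returns the enone in β-substituted form; the trisubstituted side-chain alkene is not expected to interfere.

Step 4
Reactants: 9 9-(4-methylpent-3-en-1-yl)-1,4-dioxaspiro[4.6]undec-8-en-7-one
Product: 10 9-[2-(3,3-dimethyloxiran-2-yl)ethyl]-1,4-dioxaspiro[4.6]undec-8-en-7-one (racemic at the oxirane carbon)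
Conditions: mCPBA (1.1 equiv), NaHCO3, CH2Cl2, 0 °C
Reagents that add atoms: 3-chloroperoxybenzoic acid, O=C(OO)c1cccc(Cl)c1
Why: Prilezhaev epoxidation is selective for the electron-rich trisubstituted alkene over the electron-poor enone, and the bicarbonate buffer protects the ketal; the new stereocentre is formed as a racemate and is erased in step 5.

Step 5
Reactants: 10 9-[2-(3,3-dimethyloxiran-2-yl)ethyl]-1,4-dioxaspiro[4.6]undec-8-en-7-one
Product: 11 9-(4-methyl-3-oxopentyl)-1,4-dioxaspiro[4.6]undec-8-en-7-one
Conditions: BF3·OEt2 (0.3 equiv), CH2Cl2, −78 → −40 °C; Et3N quench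
Reagents that add atoms: none
Why: Meinwald rearrangement: the Lewis acid opens the oxirane at the tertiary carbon and a 1,2-hydride shift from the adjacent carbinol carbon gives the isopropyl ketone; sub-stoichiometric BF3 at low temperature with an amine quench is chosen to spare the dioxolane, whose ionisation is disfavoured by the nearby enone carbonyl.

Step 6
Reactants: 11 9-(4-methyl-3-oxopentyl)-1,4-dioxaspiro[4.6]undec-8-en-7-one
Product: 13 8,8-ethylenedioxy-4β-hydroxy-4α-isopropyl-1β-methyl-5αH-bicyclo[5.3.0]decan-6-one (daucane numbering; 1R,4R,5R), via dimethylaluminium enolate 12 (not isolated)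
Conditions: Cu(OTf)2 (5 mol%), L* (10 mol%), AlMe3 (2.5 equiv), Et2O, −30 °C; then rt, 16 h; aq. KNaC4H4O6
Reagents that add atoms: trimethylaluminium, C[Al](C)C
Why: AlMe3 and Cu(OTf)2 generate a monovalent methylcopper–phosphoramidite species that adds to the enone (π-complex, C1–Cu bond formation, reductive elimination), and transmetallation leaves the C5=C6 dimethylaluminium enolate 12 with the double bond fixed toward C5. The closest known reaction type is the copper-catalysed asymmetric conjugate addition of trialkylaluminium reagents to 3-substituted cycloalkenones with capture of the aluminium enolate by an internal ketone. Ring A then closes by a 5-(enolexo)-exo-trig aldol addition of C5 to the tethered C4 ketone, with aluminium bridging the enolate and ketone oxygens. C1 is set by the ligand, which selects the enantiotopic face of the achiral enone; C4 is set by the aluminium chelate, which holds the carbinol oxygen on the side of the C6 carbonyl and turns the isopropyl group away; C5 is not fixed by the tether, whose kinetic preference is closure on the face that carries C2, that is cis fusion. The step therefore relies on the reversibility of a ketone–ketone aldol: on warming, the tertiary aluminium aldolate should revert to 12 and funnel into the trans-fused chelate, in which the isopropyl group lies opposite both the angular methyl group and C6. The selectivities needed are 1,4- over 1,2-methyl transfer (copper catalysis in Et2O, where AlMe3 alone attacks neither ketone at −30 °C, and a hindered isopropyl ketone), a single enolate regioisomer (guaranteed by its origin in the conjugate addition, so C7 is never deprotonated and the β-ketal cannot be eliminated) and the trans ring fusion, which is the least secure element.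

Step 7
Reactants: 13 8,8-ethylenedioxy-4β-hydroxy-4α-isopropyl-1β-methyl-5αH-bicyclo[5.3.0]decan-6-one
Product: 14 8,8-ethylenedioxy-4α-isopropyl-1β-methyl-5αH-bicyclo[5.3.0]decane-4β,6α-diol
Conditions: Me4NBH(OAc)3 (5 equiv), MeCN/AcOH (1:1), −30 → −20 °C
Reagents that add atoms: none
Why: Evans–Saksena reduction: the triacetoxyborohydride exchanges one acetate for the C4 hydroxyl and delivers hydride intramolecularly to the β face of the C6 carbonyl, on which C4 stands, so the new hydroxyl should be α (1,3-anti to O4), against the steric bias for external attack; the reagent does not reduce unactivated ketones at this temperature and leaves the ketal.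

Step 8
Reactants: 14 8,8-ethylenedioxy-4α-isopropyl-1β-methyl-5αH-bicyclo[5.3.0]decane-4β,6α-diol
Product: 15 6α-(tert-butyldimethylsilyloxy)-8,8-ethylenedioxy-4α-isopropyl-1β-methyl-5αH-bicyclo[5.3.0]decan-4β-ol
Conditions: tBuMe2SiOTf (1.2 equiv), 2,6-lutidine, CH2Cl2, −78 → −20 °C
Reagents that add atoms: tert-butyldimethylsilyl trifluoromethanesulfonate, CC(C)(C)[Si](C)(C)OS(=O)(=O)C(F)(F)F
Why: The silyl triflate silylates the secondary C6 hydroxyl much faster than the hindered tertiary C4 hydroxyl at low temperature; a bulky, non-leaving silyl ether is chosen so that C7 is shielded in step 10 and no β-acyloxy ketone ever stands beside the C8 carbonyl.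

Step 9
Reactants: 15 6α-(tert-butyldimethylsilyloxy)-8,8-ethylenedioxy-4α-isopropyl-1β-methyl-5αH-bicyclo[5.3.0]decan-4β-ol
Product: 16 6α-(tert-butyldimethylsilyloxy)-4β-hydroxy-4α-isopropyl-1β-methyl-5αH-bicyclo[5.3.0]decan-8-one
Conditions: PPTS (0.2 equiv), acetone/H2O (10:1), 45 °C
Reagents that add atoms: water, O
Why: Mild acid-catalysed ketal hydrolysis; PPTS should leave the secondary tert-butyldimethylsilyl ether intact and is too weak to promote β-elimination of the silyloxy group or dehydration of the tertiary alcohol.

Step 10
Reactants: 16 6α-(tert-butyldimethylsilyloxy)-4β-hydroxy-4α-isopropyl-1β-methyl-5αH-bicyclo[5.3.0]decan-8-one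
Product: 19 6α-(tert-butyldimethylsilyloxy)-4β-hydroxy-4α-isopropyl-1β-methyl-5αH-bicyclo[5.3.0]dec-9-en-8-one, via bis-trimethylsilylated enol ether 17 (not isolated), via C4-O-trimethylsilyl enone 18 (not isolated)
Conditions: LiN(iPr)2 (2.3 equiv), Me3SiCl (4 equiv), THF, −78 → 0 °C; then Pd(OAc)2 (1.1 equiv), MeCN, rt; then 0.5 M HCl, THF, 0 °C
Reagents that add atoms: none
Why: After the C4 hydroxyl is deprotonated, the hindered amide should remove the C9 proton under kinetic control, because abstraction at C7 is retarded by the bulk and the field effect of the adjacent C6 silyloxy group; Saegusa–Ito oxidation then gives the C9=C10 enone, which cannot isomerise further because C1 is quaternary. The tertiary O–SiMe3 group formed on the way is cleaved by the brief cold acid wash, which the tert-butyldimethylsilyl ether survives.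

Step 11
Reactants: 19 6α-(tert-butyldimethylsilyloxy)-4β-hydroxy-4α-isopropyl-1β-methyl-5αH-bicyclo[5.3.0]dec-9-en-8-one
Product: 20 6α-(tert-butyldimethylsilyloxy)-4β,9α,10α-trihydroxy-4α-isopropyl-1β-methyl-5αH-bicyclo[5.3.0]decan-8-one
Conditions: OsO4 (5 mol%), NMO (2 equiv), citric acid (1 equiv), tBuOH/H2O (1:1), rt
Reagents that add atoms: N-methylmorpholine N-oxide, C[N+]1([O-])CCOCC1; water, O
Why: Upjohn dihydroxylation: OsO4 adds suprafacially to C9=C10 from the α face, because in the trans-fused enone the C1 methyl group is axial and stands directly over the β face of C10; citric acid maintains turnover on the electron-poor alkene and keeps the medium acidic, which protects the α-ketol from isomerisation.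

Step 12
Reactants: 20 6α-(tert-butyldimethylsilyloxy)-4β,9α,10α-trihydroxy-4α-isopropyl-1β-methyl-5αH-bicyclo[5.3.0]decan-8-one
Product: 21 6α-(tert-butyldimethylsilyloxy)-4β-hydroxy-9α,10α-(isopropylidenedioxy)-4α-isopropyl-1β-methyl-5αH-bicyclo[5.3.0]decan-8-one
Conditions: Me2C(OMe)2, PPTS (cat.), CH2Cl2, rt
Reagents that add atoms: 2,2-dimethoxypropane, COC(C)(C)OC
Why: Acetal exchange closes the five-membered isopropylidene acetal on the cis-1,2-diol; it blocks O9 and O10 for the later acylation and removes the retro-aldol liability of the β-hydroxy ketone before methylenation, while the hindered tertiary C4 hydroxyl does not react.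

Step 13
Reactants: 21 6α-(tert-butyldimethylsilyloxy)-4β-hydroxy-9α,10α-(isopropylidenedioxy)-4α-isopropyl-1β-methyl-5αH-bicyclo[5.3.0]decan-8-one
Product: 22 6α-(tert-butyldimethylsilyloxy)-9α,10α-(isopropylidenedioxy)-4α-isopropyl-1β-methyl-8-methylene-5αH-bicyclo[5.3.0]decan-4β-ol
Conditions: Zn, CH2Br2, TiCl4, THF/CH2Cl2, 0 °C → rt
Reagents that add atoms: dibromomethane, BrCBr
Why: Takai–Lombardo methylenation: the geminal zinc/titanium reagent is non-basic, so the epimerisable C9 α-alkoxy centre and the β-oxygen substituents at C6 and C10 should be untouched, and it tolerates the free tertiary hydroxyl, the acetonide and the silyl ether.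

Step 14
Reactants: 22 6α-(tert-butyldimethylsilyloxy)-9α,10α-(isopropylidenedioxy)-4α-isopropyl-1β-methyl-8-methylene-5αH-bicyclo[5.3.0]decan-4β-ol
Product: 23 9α,10α-(isopropylidenedioxy)-4α-isopropyl-1β-methyl-8-methylene-5αH-bicyclo[5.3.0]decane-4β,6α-diol
Conditions: Bu4NF (2 equiv), THF, rt → 40 °C
Reagents that add atoms: none
Why: Fluoride cleaves the Si–O bond of the secondary silyl ether; the acetonide, the exocyclic alkene and the tertiary alcohol are inert, and no carbonyl remains that could suffer base-induced elimination.

Step 15
Reactants: 23 9α,10α-(isopropylidenedioxy)-4α-isopropyl-1β-methyl-8-methylene-5αH-bicyclo[5.3.0]decane-4β,6α-diol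
Product: 24 4β-hydroxy-9α,10α-(isopropylidenedioxy)-4α-isopropyl-1β-methyl-8-methylene-5αH-bicyclo[5.3.0]decan-6α-yl 3-methylbutanoate
Conditions: (iPrCH2CO)2O (1.5 equiv), DMAP (0.2 equiv), pyridine, CH2Cl2, rt
Reagents that add atoms: 3-methylbutanoic anhydride, CC(C)CC(=O)OC(=O)CC(C)C
Why: DMAP-catalysed acylation esterifies the secondary C6 hydroxyl, the only accessible free hydroxyl; the tertiary C4 hydroxyl does not acylate under these conditions and O9/O10 are blocked.

Step 16
Reactants: 24 4β-hydroxy-9α,10α-(isopropylidenedioxy)-4α-isopropyl-1β-methyl-8-methylene-5αH-bicyclo[5.3.0]decan-6α-yl 3-methylbutanoate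
Product: 25 4β,9α,10α-trihydroxy-4α-isopropyl-1β-methyl-8-methylene-5αH-bicyclo[5.3.0]decan-6α-yl 3-methylbutanoate
Conditions: AcOH/H2O (4:1), 40 °C
Reagents that add atoms: none
Why: Aqueous acetic acid hydrolyses the isopropylidene acetal; the ester, the exocyclic alkene and the tertiary alcohol tolerate these conditions, and the acid-sensitive oxirane is not yet present.

Step 17
Reactants: 25 4β,9α,10α-trihydroxy-4α-isopropyl-1β-methyl-8-methylene-5αH-bicyclo[5.3.0]decan-6α-yl 3-methylbutanoate
Product: 26 4β,9α,10α-trihydroxy-4α-isopropyl-1β-methyl-5αH-spiro[bicyclo[5.3.0]decane-8,2'-oxiran]-6α-yl 3-methylbutanoate with the oxirane oxygen α (CNP0307265.1)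
Conditions: VO(acac)2 (5 mol%), tBuOOH (1.5 equiv), CH2Cl2, 0 °C → rt
Reagents that add atoms: tert-butyl hydroperoxide, CC(C)(C)OO
Why: Vanadium-catalysed hydroxyl-directed epoxidation: the vanadium alkoxide of the allylic C9 hydroxyl delivers the peroxide oxygen to the face of the exocyclic alkene on which that hydroxyl stands, so the oxirane oxygen should be α and C14 β; the homoallylic C10 hydroxyl is on the same face, and the neutral conditions spare the ester and the new oxirane.

## Compound list

1 | cycloheptane-1,3-dione | O=C1CCCCC(=O)C1 | starting material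
2 | 1,2-bis(trimethylsilyloxy)ethane | C[Si](C)(C)OCCO[Si](C)(C)C | starting material
3 | 1,4-dioxaspiro[4.6]undecan-7-one | O=C1CCCCC2(OCCO2)C1 | intermediate
4 | trimethyl(1,4-dioxaspiro[4.6]undec-7-en-7-yloxy)silane (not isolated) | C[Si](C)(C)OC1=CCCCC2(OCCO2)C1 | intermediate
5 | 1,4-dioxaspiro[4.6]undec-8-en-7-one | O=C1C=CCCC2(OCCO2)C1 | intermediate
6 | 5-bromo-2-methylpent-2-ene | CC(C)=CCCBr | starting material
7 | (4-methylpent-3-en-1-yl)magnesium bromide (not isolated) | CC(C)=CCC[Mg]Br | intermediate
8 | trimethyl{[9-(4-methylpent-3-en-1-yl)-1,4-dioxaspiro[4.6]undec-7-en-7-yl]oxy}silane (racemic, not isolated) | C[Si](C)(C)OC1=CC(CCC=C(C)C)CCC2(OCCO2)C1 | intermediate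
9 | 9-(4-methylpent-3-en-1-yl)-1,4-dioxaspiro[4.6]undec-8-en-7-one | O=C1C=C(CCC=C(C)C)CCC2(OCCO2)C1 | intermediate
10 | 9-[2-(3,3-dimethyloxiran-2-yl)ethyl]-1,4-dioxaspiro[4.6]undec-8-en-7-one (racemic) | O=C1C=C(CCC3OC3(C)C)CCC2(OCCO2)C1 | intermediate
11 | 9-(4-methyl-3-oxopentyl)-1,4-dioxaspiro[4.6]undec-8-en-7-one | O=C1C=C(CCC(=O)C(C)C)CCC2(OCCO2)C1 | intermediate
12 | dimethylaluminium C7=C8 enolate of (9R)-9-methyl-9-(4-methyl-3-oxopentyl)-1,4-dioxaspiro[4.6]undecan-7-one (not isolated) | C[Al](C)OC1=C[C@](C)(CCC(=O)C(C)C)CCC2(OCCO2)C1 | intermediate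
13 | 8,8-ethylenedioxy-4β-hydroxy-4α-isopropyl-1β-methyl-5αH-bicyclo[5.3.0]decan-6-one (1R,4R,5R) | O=C1CC3(OCCO3)CC[C@@]2(C)CC[C@@](O)(C(C)C)[C@H]12 | intermediate
14 | 8,8-ethylenedioxy-4α-isopropyl-1β-methyl-5αH-bicyclo[5.3.0]decane-4β,6α-diol | O[C@H]1CC3(OCCO3)CC[C@@]2(C)CC[C@@](O)(C(C)C)[C@H]12 | intermediate
15 | 6α-(tert-butyldimethylsilyloxy)-8,8-ethylenedioxy-4α-isopropyl-1β-methyl-5αH-bicyclo[5.3.0]decan-4β-ol | CC(C)(C)[Si](C)(C)O[C@H]1CC3(OCCO3)CC[C@@]2(C)CC[C@@](O)(C(C)C)[C@H]12 | intermediate
16 | 6α-(tert-butyldimethylsilyloxy)-4β-hydroxy-4α-isopropyl-1β-methyl-5αH-bicyclo[5.3.0]decan-8-one | CC(C)(C)[Si](C)(C)O[C@H]1CC(=O)CC[C@@]2(C)CC[C@@](O)(C(C)C)[C@H]12 | intermediate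
17 | 6α-(tert-butyldimethylsilyloxy)-4α-isopropyl-1β-methyl-4β,8-bis(trimethylsilyloxy)-5αH-bicyclo[5.3.0]dec-8-ene (not isolated) | CC(C)(C)[Si](C)(C)O[C@H]1CC(O[Si](C)(C)C)=CC[C@@]2(C)CC[C@@](O[Si](C)(C)C)(C(C)C)[C@H]12 | intermediate
18 | 6α-(tert-butyldimethylsilyloxy)-4α-isopropyl-1β-methyl-4β-(trimethylsilyloxy)-5αH-bicyclo[5.3.0]dec-9-en-8-one (not isolated) | CC(C)(C)[Si](C)(C)O[C@H]1CC(=O)C=C[C@@]2(C)CC[C@@](O[Si](C)(C)C)(C(C)C)[C@H]12 | intermediate
19 | 6α-(tert-butyldimethylsilyloxy)-4β-hydroxy-4α-isopropyl-1β-methyl-5αH-bicyclo[5.3.0]dec-9-en-8-one | CC(C)(C)[Si](C)(C)O[C@H]1CC(=O)C=C[C@@]2(C)CC[C@@](O)(C(C)C)[C@H]12 | intermediate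
20 | 6α-(tert-butyldimethylsilyloxy)-4β,9α,10α-trihydroxy-4α-isopropyl-1β-methyl-5αH-bicyclo[5.3.0]decan-8-one | CC(C)(C)[Si](C)(C)O[C@H]1CC(=O)[C@@H](O)[C@@H](O)[C@@]2(C)CC[C@@](O)(C(C)C)[C@H]12 | intermediate
21 | 6α-(tert-butyldimethylsilyloxy)-4β-hydroxy-9α,10α-(isopropylidenedioxy)-4α-isopropyl-1β-methyl-5αH-bicyclo[5.3.0]decan-8-one | CC(C)(C)[Si](C)(C)O[C@H]1CC(=O)[C@H]3OC(C)(C)O[C@H]3[C@@]2(C)CC[C@@](O)(C(C)C)[C@H]12 | intermediate
22 | 6α-(tert-butyldimethylsilyloxy)-9α,10α-(isopropylidenedioxy)-4α-isopropyl-1β-methyl-8-methylene-5αH-bicyclo[5.3.0]decan-4β-ol | CC(C)(C)[Si](C)(C)O[C@H]1CC(=C)[C@H]3OC(C)(C)O[C@H]3[C@@]2(C)CC[C@@](O)(C(C)C)[C@H]12 | intermediate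
23 | 9α,10α-(isopropylidenedioxy)-4α-isopropyl-1β-methyl-8-methylene-5αH-bicyclo[5.3.0]decane-4β,6α-diol | O[C@H]1CC(=C)[C@H]3OC(C)(C)O[C@H]3[C@@]2(C)CC[C@@](O)(C(C)C)[C@H]12 | intermediate
24 | 4β-hydroxy-9α,10α-(isopropylidenedioxy)-4α-isopropyl-1β-methyl-8-methylene-5αH-bicyclo[5.3.0]decan-6α-yl 3-methylbutanoate | CC(C)CC(=O)O[C@H]1CC(=C)[C@H]3OC(C)(C)O[C@H]3[C@@]2(C)CC[C@@](O)(C(C)C)[C@H]12 | intermediate
25 | 4β,9α,10α-trihydroxy-4α-isopropyl-1β-methyl-8-methylene-5αH-bicyclo[5.3.0]decan-6α-yl 3-methylbutanoate | CC(C)CC(=O)O[C@H]1CC(=C)[C@@H](O)[C@@H](O)[C@@]2(C)CC[C@@](O)(C(C)C)[C@H]12 | intermediate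
26 | (1S,4R,5S,6S,8S,9S,10S)-8α,14-epoxy-4β,9α,10α-trihydroxy-5αH-daucan-6α-yl 3-methylbutanoate (CNP0307265.1) | CC(C)CC(=O)O[C@H]1C[C@]2(CO2)[C@@H](O)[C@@H](O)[C@@]2(C)CC[C@@](O)(C(C)C)[C@H]12 | target

## Step count and least certain steps

Total step count: 17. Longest linear sequence: 17 steps (1 to 26); the route is fully linear, with 2 and 6 entering as building blocks.

Step 6 (key step). The most likely failure is closure of ring A under kinetic control on the enolate face that carries the tether, giving the cis-fused aldolate, combined with slow or unfavourable equilibration of the strongly bound aluminium aldolate toward the trans-fused chelate. The preference between the two chelated aldolates is small, so the ring fusion is not assured. Lesser risks are methyl transfer to the side-chain ketone and Lewis-acid opening of the β-keto ketal.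
- Fallback, from 11 back to 13: run the same copper-catalysed methyl addition but trap the aluminium enolate with Me3SiOTf to give the silyl enol ether F1. Then release the C5 enolate regiospecifically from F1 with KOtBu in THF at −78 → 0 °C. The aldol then runs through a potassium aldolate, whose retro-aldol is much faster, and can be equilibrated and quenched with buffer to give 13. This separates the enantio-determining step from the ring closure and lets counter-ion, temperature and time of the aldol be chosen independently.

Step 1. The likely failure is acid-mediated opening of the β-keto ketal to the 2-hydroxyethyl vinylogous ester, or over-ketalisation, because a 1,3-dione offers a conjugated alternative to the ketal.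
- Fallback, from 1 back to 3: mono-reduction with NaBH4 (0.3 equiv, EtOH, 0 °C) to 3-hydroxycycloheptan-1-one F2. Ketalisation of this simple ketone with ethane-1,2-diol and PPTS (benzene, water removal) gives the hydroxy ketal F3. Oxidation with Dess–Martin periodinane and NaHCO3 gives 3. The ketal is thus formed where no vinylogous ester is possible.

Step 5. The likely failure is loss of the dioxolane under the Lewis acid (opening toward the enone carbonyl), together with competing alkyl shift or elimination of the opened epoxide.
- Fallback, from 9 back to 11, bypassing 10: chemoselective Upjohn dihydroxylation of the electron-rich side-chain alkene (OsO4 cat., NMO) gives the diol F4. Oxidation of its secondary hydroxyl with Dess–Martin periodinane and NaHCO3 gives the α-hydroxy ketone F5. Reductive cleavage of the tertiary α-hydroxyl with SmI2 (THF/MeOH, −78 °C) gives 11. All three steps are neutral or buffered.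

Step 7. The likely failure is poor ligand exchange of the borohydride onto the hindered tertiary C4 hydroxyl. Hydride would then arrive externally on the more open α face and give the 6β-alcohol.
- Fallback, from 13 back to 14: accept external delivery with NaBH4 (MeOH, −40 °C) to give the 6β-epimer F6. Invert C6 by Mitsunobu reaction with 4-nitrobenzoic acid (PPh3, DIAD, toluene) to the 6α-ester F7. Cleave the ester with K2CO3 in MeOH to give 14.

Step 10. The likely failure is incomplete regiocontrol of the kinetic deprotonation. Proton abstraction at C7 would lead to the wrong enol ether or to loss of the C6 silyloxy group by β-elimination.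
- Fallback, from 14 back to 19: hydrolyse the ketal of 14 first (PPTS, acetone/H2O) to the keto diol F8. Treat F8 with LiN(iPr)2 (3.3 equiv) so that the C6 alkoxide steers the carbon deprotonation to the remote C9 by charge repulsion. Silylate with Me3SiCl to the tris(trimethylsilyl) enol ether F9, oxidise with Pd(OAc)2 to the bis(trimethylsilyl) enone F10, and wash with dilute acid to obtain the hydroxy enone F11. Silylation of the C6 hydroxyl of F11 with tBuMe2SiOTf and 2,6-lutidine rejoins the route at 19.

Further compounds

F1 | step 6 | trimethylsilyl C7=C8 enol ether of (9R)-9-methyl-9-(4-methyl-3-oxopentyl)-1,4-dioxaspiro[4.6]undecan-7-one | C[Si](C)(C)OC1=C[C@](C)(CCC(=O)C(C)C)CCC2(OCCO2)C1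
F2 | step 1 | 3-hydroxycycloheptan-1-one (racemic) | O=C1CCCCC(O)C1
F3 | step 1 | 1,4-dioxaspiro[4.6]undecan-7-ol (racemic) | OC1CCCCC2(OCCO2)C1
F4 | step 5 | 9-(3,4-dihydroxy-4-methylpentyl)-1,4-dioxaspiro[4.6]undec-8-en-7-one (racemic) | O=C1C=C(CCC(O)C(C)(C)O)CCC2(OCCO2)C1
F5 | step 5 | 9-(4-hydroxy-4-methyl-3-oxopentyl)-1,4-dioxaspiro[4.6]undec-8-en-7-one | O=C1C=C(CCC(=O)C(C)(C)O)CCC2(OCCO2)C1
F6 | step 7 | 8,8-ethylenedioxy-4α-isopropyl-1β-methyl-5αH-bicyclo[5.3.0]decane-4β,6β-diol | O[C@@H]1CC3(OCCO3)CC[C@@]2(C)CC[C@@](O)(C(C)C)[C@H]12
F7 | step 7 | 8,8-ethylenedioxy-4β-hydroxy-4α-isopropyl-1β-methyl-5αH-bicyclo[5.3.0]decan-6α-yl 4-nitrobenzoate | O=C(O[C@H]1CC3(OCCO3)CC[C@@]2(C)CC[C@@](O)(C(C)C)[C@H]12)c1ccc(cc1)[N+](=O)[O-]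
F8 | step 10 | 4β,6α-dihydroxy-4α-isopropyl-1β-methyl-5αH-bicyclo[5.3.0]decan-8-one | O[C@H]1CC(=O)CC[C@@]2(C)CC[C@@](O)(C(C)C)[C@H]12
F9 | step 10 | 4α-isopropyl-1β-methyl-4β,6α,8-tris(trimethylsilyloxy)-5αH-bicyclo[5.3.0]dec-8-ene | C[Si](C)(C)O[C@H]1CC(O[Si](C)(C)C)=CC[C@@]2(C)CC[C@@](O[Si](C)(C)C)(C(C)C)[C@H]12
F10 | step 10 | 4α-isopropyl-1β-methyl-4β,6α-bis(trimethylsilyloxy)-5αH-bicyclo[5.3.0]dec-9-en-8-one | C[Si](C)(C)O[C@H]1CC(=O)C=C[C@@]2(C)CC[C@@](O[Si](C)(C)C)(C(C)C)[C@H]12
F11 | step 10 | 4β,6α-dihydroxy-4α-isopropyl-1β-methyl-5αH-bicyclo[5.3.0]dec-9-en-8-one | O[C@H]1CC(=O)C=C[C@@]2(C)CC[C@@](O)(C(C)C)[C@H]12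
A1 | alternative 1 | bicyclo[5.3.0]deca-3,5-diene with 4-isopropyl, 1β-methyl, 8-silyloxy and 9α,10α-isopropylidenedioxy groups (daucane numbering) | C1[C@H](O[Si](C)(C)C(C)(C)C)[C@H]3OC(C)(C)O[C@H]3[C@@]2(C)CC=C(C(C)C)C2=C1
A2 | alternative 1 | open-chain dienyne: C1 quaternary carbon bearing methyl, allyl and 3-methylbut-1-ynyl groups and a C10–C6 chain with the 9,10-acetonide, 8-silyloxy group and terminal vinyl | C=CC[C@H](O[Si](C)(C)C(C)(C)C)[C@H]1OC(C)(C)O[C@H]1[C@@](C)(CC=C)C#CC(C)C
A3 | alternative 2 | 1β-methyl-6-methylene-5αH-bicyclo[5.3.0]decane-4,8-dione (daucane numbering) | C=C1CC(=O)CC[C@@]2(C)CCC(=O)[C@H]12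
A4 | alternative 2 | 5-methyl-cis-bicyclo[3.3.0]octane-2,8-dione | O=C1CC[C@@]2(C)CCC(=O)C12
A5 | alternative 2 | propa-1,2-diene | C=C=C
A6 | alternative 3 | methyl 10α-(tert-butyldimethylsilyloxy)-4,4-ethylenedioxy-1β-methylbicyclo[5.3.0]deca-5,8-diene-8-carboxylate (daucane numbering) | C1C(C(=O)OC)=C[C@@H](O[Si](C)(C)C(C)(C)C)[C@@]2(C)CCC3(OCCO3)C2=C1
A7 | alternative 3 | 6-ethenyl-7-methyl-1,4-dioxaspiro[4.4]non-6-ene | C=CC1=C(C)CCC12OCCO2
A8 | alternative 3 | methyl (E)-4-(tert-butyldimethylsilyloxy)-2-diazobut-3-enoate | COC(=O)C(=[N+]=[N-])/C=C/O[Si](C)(C)C(C)(C)C
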